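The chain is numbered C1 (benzylic) to C8. The syn-3,5-dioxygenation is traced back to a ring in which O3, C3, C4, C5, C6 and C7 are the six atoms of a 2,3-dihydro-4H-pyran-4-one, with C5 as the carbonyl and C7 as the enol-ether carbon. One catalytic asymmetric operation joins a benzyl-protected 3-arylpropanal (C1–C3) to 1-methoxy-3-(trimethylsilyloxy)buta-1,3-diene (C4–C7). It makes C3–C4 and O3–C7, closes the ring and fixes C3. A chair derived from this ring relays C3 to C5 through an axial-alcohol reduction. Wittig methylenation of the lactol then opens the ring and adds C8. The precursor is achiral, carries only ethers beside the formyl group, and lies two steps from dihydroconiferyl alcohol.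

Key step: step 3

Assumption: (R)-BINOL on titanium is taken to send carbon nucleophiles to the Re face of a linear aldehyde, as it does with allylstannanes. The sense is to be confirmed on 7 by chiral HPLC against material made with (S)-BINOL, and the ligand enantiomer is exchanged if the check demands it.

Step 1
Reactants: 1 dihydroconiferyl alcohol; 2 benzyl bromide
Product: 3 3-[4-(benzyloxy)-3-methoxyphenyl]propan-1-ol
Conditions: BnBr, K2CO3, acetone, reflux
Reagents that add atoms: benzyl bromide, BrCc1ccccc1
Why: Williamson ether synthesis in which K2CO3 deprotonates only the phenol, so the phenoxide is benzylated and the primary alcohol stays free.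

Step 2
Reactants: 3 3-[4-(benzyloxy)-3-methoxyphenyl]propan-1-ol
Product: 4 3-[4-(benzyloxy)-3-methoxyphenyl]propanal
Conditions: TEMPO (10 mol%), PhI(OAc)2, CH2Cl2, rt
Reagents that add atoms: none
Why: Oxoammonium (TEMPO) oxidation with PhI(OAc)2 as terminal oxidant should stop at the aldehyde in anhydrous CH2Cl2 and leave both aryl ethers untouched.

Step 3
Reactants: 4 3-[4-(benzyloxy)-3-methoxyphenyl]propanal; 5 (E)-1-methoxy-3-(trimethylsilyloxy)buta-1,3-diene
Product: 7 (2S)-2-{2-[4-(benzyloxy)-3-methoxyphenyl]ethyl}-2,3-dihydro-4H-pyran-4-one, via silylated aldol adduct 6 (not isolated)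
Conditions: (R)-BINOL (20 mol%), Ti(OiPr)4 (10 mol%), CF3CO2H (0.3 mol%), 4 Å MS, Et2O, reflux, then 4 and 5, −78 → −20 °C; then CF3CO2H, CH2Cl2, 0 °C → rt
Reagents that add atoms: (E)-1-methoxy-3-(trimethylsilyloxy)buta-1,3-diene, CO/C=C/C(=C)O[Si](C)(C)C
Why: The BINOLate of tetravalent titanium binds the formyl oxygen of 4, and the unsubstituted diene terminus of 5 (future C4) attacks C3 through an open transition state, a Mukaiyama aldol addition that gives silyl ether 6. CF3CO2H then frees O3, which adds to C7 of the β-methoxy enone in a 6-endo-trig conjugate closure, and loss of methanol leaves the vinylogous ester of 7. The closest known reaction type is the BINOL–titanium-catalysed formal hetero-Diels–Alder reaction of this diene with linear aliphatic aldehydes. C3 is the only new stereocentre and is governed by the axial chirality of (R)-BINOL, which should leave the Re face of the aldehyde open and so give the S configuration. The step needs enantioface selectivity and cross-addition without self-aldol of the enolisable aldehyde; the slim unbranched CH2CH2Ar chain suits the catalyst pocket, and the benzyl cap removes the phenolic OH that would exchange with BINOL on titanium. Regiochemistry is built into the diene, because the silyl enol ether makes its CH2 terminus the nucleophile and the methoxy-bearing carbon the electrophile for ring closure.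

Step 4
Reactants: 7 (2S)-dihydropyranone; 8 methanol
Product: 9 (2S,6R)-2-{2-[4-(benzyloxy)-3-methoxyphenyl]ethyl}-6-methoxyoxan-4-one (methoxy axial, trans to the side chain)
Conditions: MeOH (solvent), camphorsulfonic acid (10 mol%), 0 °C → rt; Et3N added before concentration
Reagents that add atoms: methanol, CO
Why: Acid-catalysed oxa-Michael addition in which protonation of the vinylogous ester makes C7 an oxocarbenium carbon, the large excess of methanol adds there, and equilibration places the methoxy group axial (anomeric effect) at a centre that step 6 erases.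

Step 5
Reactants: 9 (2S,6R)-methoxy ketone
Product: 10 (2S,4S,6R)-2-{2-[4-(benzyloxy)-3-methoxyphenyl]ethyl}-6-methoxyoxan-4-ol (hydroxyl axial)
Conditions: LiBH(s-Bu)3, THF, −78 °C; then NaOH, H2O2, 0 °C
Reagents that add atoms: none
Why: Bulky trialkylborohydride reduction of a chair oxan-4-one, in which hydride arrives equatorially because the axial path is blocked by the axial C7 methoxy group and the axial ring hydrogen, so the C5 hydroxyl becomes axial and trans to the C3 side chain, which is the syn-3,5 relation and the R configuration at C5 of the target.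

Step 6
Reactants: 10 (2S,4S,6R)-methoxy alcohol
Product: 11 (4S,6S)-6-{2-[4-(benzyloxy)-3-methoxyphenyl]ethyl}oxane-2,4-diol (lactol, both anomers)
Conditions: 1 M HCl, THF, rt
Reagents that add atoms: water, O
Why: Acid hydrolysis of a 2-deoxy-type methyl pyranoside, which ionises easily because C6 carries no electron-withdrawing group, while the benzyl ether and both carbinol centres are not involved.

Step 7
Reactants: 11 lactol; 12 methyltriphenylphosphonium bromide
Product: 15 (3S,5R)-1-[4-(benzyloxy)-3-methoxyphenyl]oct-7-ene-3,5-diol, via methylidenetriphenylphosphorane 13 (not isolated), via open-chain hydroxy aldehyde 14 (not isolated)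
Conditions: Ph3PCH3Br (4 equiv), KOtBu (3.8 equiv), THF, 0 °C; then 11, 0 °C → rt
Reagents that add atoms: methyltriphenylphosphonium bromide, C[P+](c1ccccc1)(c1ccccc1)c1ccccc1.[Br-]
Why: Wittig methylenation of a lactol, in which base opens 11 to aldehyde 14 and the non-stabilised ylide 13 traps it, while the extra ylide converts the hydroxyl groups into alkoxides that are poor leaving groups, so β-elimination is held back and C3 and C5 are untouched.

Step 8
Reactants: 15 alkene diol; 16 acetic anhydride
Product: 17 (3S,5R)-1-[4-(benzyloxy)-3-methoxyphenyl]oct-7-ene-3,5-diyl diacetate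
Conditions: Ac2O, pyridine, DMAP (cat.), CH2Cl2, rt
Reagents that add atoms: acetic anhydride, CC(=O)OC(C)=O
Why: DMAP-catalysed acylation esterifies both secondary alcohols with retention, and the phenol cannot compete because it is still benzylated.

Step 9
Reactants: 17 diacetate
Product: 18 (3S,5R)-1-(4-hydroxy-3-methoxyphenyl)octane-3,5-diyl diacetate (target)
Conditions: H2 (1 atm), 10% Pd/C, EtOAc, rt
Reagents that add atoms: none
Why: Heterogeneous catalytic hydrogenation saturates the terminal C7=C8 alkene and hydrogenolyses the benzyl aryl ether in one operation, and both acetates survive because they sit on carbons that are neither benzylic nor allylic.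

Compound list
1 | dihydroconiferyl alcohol, 4-(3-hydroxypropyl)-2-methoxyphenol | COc1cc(CCCO)ccc1O | starting material
2 | benzyl bromide | BrCc1ccccc1 | starting material
3 | 3-[4-(benzyloxy)-3-methoxyphenyl]propan-1-ol | OCCCc1ccc(OCc2ccccc2)c(OC)c1 | intermediate
4 | 3-[4-(benzyloxy)-3-methoxyphenyl]propanal | O=CCCc1ccc(OCc2ccccc2)c(OC)c1 | intermediate
5 | (E)-1-methoxy-3-(trimethylsilyloxy)buta-1,3-diene | CO/C=C/C(=C)O[Si](C)(C)C | starting material
6 | (1E,5S)-7-[4-(benzyloxy)-3-methoxyphenyl]-1-methoxy-5-(trimethylsilyloxy)hept-1-en-3-one | CO/C=C/C(=O)C[C@H](CCc1ccc(OCc2ccccc2)c(OC)c1)O[Si](C)(C)C | intermediate (not isolated)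
7 | (2S)-2-{2-[4-(benzyloxy)-3-methoxyphenyl]ethyl}-2,3-dihydro-4H-pyran-4-one | O=C1C=CO[C@@H](CCc2ccc(OCc3ccccc3)c(OC)c2)C1 | intermediate
8 | methanol | CO | starting material
9 | (2S,6R)-2-{2-[4-(benzyloxy)-3-methoxyphenyl]ethyl}-6-methoxyoxan-4-one | CO[C@H]1CC(=O)C[C@H](CCc2ccc(OCc3ccccc3)c(OC)c2)O1 | intermediate
10 | (2S,4S,6R)-2-{2-[4-(benzyloxy)-3-methoxyphenyl]ethyl}-6-methoxyoxan-4-ol | CO[C@H]1C[C@@H](O)C[C@H](CCc2ccc(OCc3ccccc3)c(OC)c2)O1 | intermediate
11 | (4S,6S)-6-{2-[4-(benzyloxy)-3-methoxyphenyl]ethyl}oxane-2,4-diol, anomeric mixture | OC1C[C@@H](O)C[C@H](CCc2ccc(OCc3ccccc3)c(OC)c2)O1 | intermediate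
12 | methyltriphenylphosphonium bromide | C[P+](c1ccccc1)(c1ccccc1)c1ccccc1.[Br-] | starting material
13 | methylidenetriphenylphosphorane | C=P(c1ccccc1)(c1ccccc1)c1ccccc1 | intermediate (not isolated)
14 | (3S,5S)-7-[4-(benzyloxy)-3-methoxyphenyl]-3,5-dihydroxyheptanal | O=CC[C@H](C[C@H](CCc1ccc(OCc2ccccc2)c(OC)c1)O)O | intermediate (not isolated)
15 | (3S,5R)-1-[4-(benzyloxy)-3-methoxyphenyl]oct-7-ene-3,5-diol | C=CC[C@H](C[C@H](CCc1ccc(OCc2ccccc2)c(OC)c1)O)O | intermediate
16 | acetic anhydride | CC(=O)OC(C)=O | starting material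
17 | (3S,5R)-1-[4-(benzyloxy)-3-methoxyphenyl]oct-7-ene-3,5-diyl diacetate | C=CC[C@H](C[C@H](CCc1ccc(OCc2ccccc2)c(OC)c1)OC(C)=O)OC(C)=O | intermediate
18 | (3S,5R)-1-(4-hydroxy-3-methoxyphenyl)octane-3,5-diyl diacetate | CCC[C@H](C[C@H](CCc1ccc(O)c(OC)c1)OC(C)=O)OC(C)=O | target

Total step count: 9. Longest linear sequence: 9 steps (1 → 18).

Steps most likely to fail

Step 3. The moisture-sensitive catalyst may stall, enantioface selectivity may erode, or the enolisable aldehyde may self-condense.
- The fallback sets C3 by hydrogenation instead of by C–C bond formation. It starts from 4 and returns at 7.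
- SnCl2-catalysed homologation of 4 with ethyl diazoacetate (Roskamp reaction) should give ethyl 5-[4-(benzyloxy)-3-methoxyphenyl]-3-oxopentanoate F1.
- Noyori hydrogenation with RuCl2[(S)-BINAP] under H2 in EtOH should give ethyl (3S)-5-[4-(benzyloxy)-3-methoxyphenyl]-3-hydroxypentanoate F2.
- MeNH(OMe)·HCl with i-PrMgCl converts this into (3S)-5-[4-(benzyloxy)-3-methoxyphenyl]-3-hydroxy-N-methoxy-N-methylpentanamide F3.
- Excess HC≡CMgBr gives (5S)-7-[4-(benzyloxy)-3-methoxyphenyl]-5-hydroxyhept-1-yn-3-one F4.
- A 6-endo-dig oxa-Michael closure with catalytic Ph3PAuCl/AgOTf in CH2Cl2 then delivers 7.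

Step 4. The addition may stay incomplete because the equilibrium with the vinylogous ester is not far on the product side. Methanol may also be lost again on concentration, and the C5 carbonyl may be ketalised in acidic methanol.
- The fallback replaces the oxygen nucleophile by a soft sulfur nucleophile. It starts from 7 and returns at 11.
- PhSH with catalytic Et3N in CH2Cl2 (thia-Michael addition) should give (2S,6S)-2-{2-[4-(benzyloxy)-3-methoxyphenyl]ethyl}-6-(phenylsulfanyl)oxan-4-one F5.
- LiBH(s-Bu)3 at −78 °C with a non-oxidative work-up should give the axial alcohol (2S,4S,6S)-2-{2-[4-(benzyloxy)-3-methoxyphenyl]ethyl}-6-(phenylsulfanyl)oxan-4-ol F6.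
- Thiophilic hydrolysis with AgNO3 and 2,6-lutidine in aqueous THF then leads to lactol 11.

Step 7. The open hydroxy aldehyde may undergo β-elimination or retro-aldol cleavage under the basic ylide, or the lactol may open too slowly.
- The fallback divides the olefination into a carbonyl addition and a separate acid-induced elimination (Peterson olefination). It starts from 11 and returns at 15.
- Excess Me3SiCH2MgCl in THF should give (3S,5S)-1-[4-(benzyloxy)-3-methoxyphenyl]-8-(trimethylsilyl)octane-3,5,7-triol F7 as C7 epimers.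
- BF3·OEt2 in CH2Cl2 at 0 °C then eliminates the β-hydroxysilane to give alkene diol 15.

Further compounds
F1 | step 3 | ethyl 5-[4-(benzyloxy)-3-methoxyphenyl]-3-oxopentanoate | CCOC(=O)CC(=O)CCc1ccc(OCc2ccccc2)c(OC)c1
F2 | step 3 | ethyl (3S)-5-[4-(benzyloxy)-3-methoxyphenyl]-3-hydroxypentanoate | CCOC(=O)C[C@H](CCc1ccc(OCc2ccccc2)c(OC)c1)O
F3 | step 3 | (3S)-5-[4-(benzyloxy)-3-methoxyphenyl]-3-hydroxy-N-methoxy-N-methylpentanamide | CON(C)C(=O)C[C@H](CCc1ccc(OCc2ccccc2)c(OC)c1)O
F4 | step 3 | (5S)-7-[4-(benzyloxy)-3-methoxyphenyl]-5-hydroxyhept-1-yn-3-one | C#CC(=O)C[C@H](CCc1ccc(OCc2ccccc2)c(OC)c1)O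
F5 | step 4 | (2S,6S)-2-{2-[4-(benzyloxy)-3-methoxyphenyl]ethyl}-6-(phenylsulfanyl)oxan-4-one | c1ccccc1S[C@H]1CC(=O)C[C@H](CCc2ccc(OCc3ccccc3)c(OC)c2)O1
F6 | step 4 | (2S,4S,6S)-2-{2-[4-(benzyloxy)-3-methoxyphenyl]ethyl}-6-(phenylsulfanyl)oxan-4-ol | c1ccccc1S[C@H]1C[C@@H](O)C[C@H](CCc2ccc(OCc3ccccc3)c(OC)c2)O1
F7 | step 7 | (3S,5S)-1-[4-(benzyloxy)-3-methoxyphenyl]-8-(trimethylsilyl)octane-3,5,7-triol, C7 epimers | C[Si](C)(C)CC(O)C[C@H](C[C@H](CCc1ccc(OCc2ccccc2)c(OC)c1)O)O
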